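A constant first-order constant k for the loss of starting material (the logarithm of the ratio of two readings, over the time between them) is impossible in the ash run, where it reads 0.177 /d from 2.08 d to 4.00 d but 0.0511 /d from 6.00 d to 12.0 d, so k is what I watch on a repeat.

the same everywhere: free catalyst 20 mM
- ash: starting material 2 M; reagent 1.4 M; protic impurity 0.020 M; run made earlier
- cedar: starting material 2 M; reagent 1.4 M; protic impurity 0.030 M; run made earlier
- oak: starting material 3 M; reagent 1.4 M; protic impurity 0.040 M; run made earlier
- flask: starting material 2.0 M; reagent 1.40 M; protic impurity 0.0400 M; time 12 d

| run | time / d | starting material / % | product / % |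
|---|---|---|---|
| ash | 2.08 | 54.4 | 15.8 |
| ash | 4.00 | 38.7 | 28.8 |
| ash | 6.00 | 30.3 | 37.0 |
| ash | 8.00 | 26.5 | 41.9 |
| ash | 10.0 | 24.4 | 44.3 |
| ash | 12.0 | 22.3 | 46.1 |
| cedar | 2.08 | 54.6 | 16.0 |
| cedar | 4.00 | 39.2 | 27.6 |
| cedar | 6.00 | 31.4 | 37.1 |
| cedar | 8.00 | 26.3 | 41.0 |
| cedar | 10.0 | 24.5 | 44.4 |
| cedar | 12.0 | 23.3 | 45.7 |
| oak | 1.04 | 70.7 | 5.4 |
| oak | 3.00 | 47.3 | 20.1 |
| oak | 6.00 | 33.5 | 32.1 |
| oak | 8.00 | 29.1 | 36.0 |
| oak | 12.0 | 23.0 | 39.7 |

(standard deviation of a reading: 0.5 percentage points)

* at 12 d, what has stopped the reaction, if anything has (forward and back rates have come level / it is still moving / no working catalyst is left / the reagent has run out first / all of the starting material has reacted)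
* how much of the starting material has reacted by 12 d
* how much product there is at 12 d, in percent of the starting material charged
* amount of product if the flask were left three thousand times as long, in percent of the starting material charged

- candidate steps: starting material + free catalyst -> free catalyst + open intermediate; free catalyst + open intermediate <-> catalyst intermediate; reagent + catalyst intermediate -> free catalyst + product; free catalyst -> spent catalyst; starting material + protic impurity -> quenched substrate
- the reaction counts as stopped when no species that holds the starting material changes by six tenths of a point or more over the second half of the time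

1. I take the main step first: with the early k held to 12 d, the flask would keep 12.0% of its starting material, yet ash and cedar average 22.8% there.

2. I add catalyst death: the two windows have midpoints 5.96 d apart, which gives 3.32 d for h, the catalyst half-life, the time for k and so the working catalyst to fall to half; it is a reading and carries the scatter of 0.5 percentage points. The flask's 12 d is 3.61 such half-lives, so the share of the catalyst's total work still to come is f = 8.16%.

3. I add the rest. The protic impurity takes 2.00% of the starting material, one for one. The ash gap of 31.6% at 12.0 d stands as open intermediate, catalyst intermediate and quenched substrate. In the flask reagent is the limiting reagent, capping product at 70.0%. Ash starting material still falls 8 points from 6.00 d to 12.0 d, so I say the flask is still moving, and from the ash and cedar averages I take 77.2% reacted and 45.9% product. That product leaves 34.4% of the reagent; stretching the logarithm of that share by 1/(1-f) gives 48.1% in the long run.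

The forecast says it is still moving, with 77.3% reacted, 45.8% product and 50.5% in the long run, holding that “catalyst is dying, not equilibrating”; its long-run product stands 2.4 points above mine.

The flask gives: it is still moving, with 77.8% reacted, 46.0% product and 49.8% in the long run, 1.7 points above my figure. starting material + free catalyst → free catalyst + open intermediate (k = 2.30 × 10⁻⁴ /M/s); free catalyst + open intermediate ⇌ catalyst intermediate (K = 0.730 /M, k = 5.90 × 10⁻⁴ /M/s); reagent + catalyst intermediate → free catalyst + product (k = 8.50 × 10⁻⁴ /M/s); free catalyst → spent catalyst (k = 2.80 × 10⁻⁶ /s); starting material + protic impurity → quenched substrate (k = 3.40 × 10⁻⁴ /M/s)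

At 12 d the flask holds 7.39% of its catalyst charge as free catalyst, 2.14% as catalyst intermediate and 90.5% as spent catalyst, against the 8.16% that h gave. Taking the same h for the neighbour charged with 0.080 M of free catalyst gives 8.16% again, against its 8.40% free catalyst and 3.39% catalyst intermediate, and that neighbour reaches 69.9% product with 0.103% of its reagent left.

The numbers in the tables were computed for substances that don't exist.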